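The constants used here stand for no real mixture; the rest is arithmetic.

If Friday's flask and its neighbours are run again, the clock to watch is the time target takes to fall back.

    starting material + reagent ⇌ target (K1 = 1.65 M⁻¹, k1 = 0.0417 M⁻¹ s⁻¹)
    second substrate + reagent ⇌ second product (K2 = 1.2 M⁻¹, k2 = 0.0439 M⁻¹ s⁻¹)
    second substrate + protic impurity → quenched substrate (k3 = 0.709 M⁻¹ s⁻¹)

all flasks: second substrate 0.300 M; protic impurity 0.0300 M
- Friday's: starting material 0.30 M; reagent 0.750 M; time 20 min; a closed flask charged with all of it at once and left for 20 min
- Tuesday's: starting material 0.30 M; reagent 0.750 M (fed, over 16.0 min); time 20 min; a stirred flask in which reagent is dosed at a steady rate over 16.0 min without added volume, worked up at 20 min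
- Wednesday's: starting material 0.30 M (fed, over 16.0 min); reagent 0.750 M; time 20 min; a stirred flask in which starting material is dosed at a steady rate over 16.0 min without added volume, worked up at 20 min
- Monday's: starting material 0.30 M; reagent 0.750 M; one stirred flow tank at steady state, fed with the mixture as stated, mean residence time 20 min

- the stated concentrations are those of everything mixed, before any reaction; amounts are the same in each set-up
- the feed brings no volume worth counting
- run time (Friday's): 20 min

- the set-up with the highest amount of target at the outlet or at the end, in percent of the starting material put in ("none" if the first two lie within 2 percentage points) (Friday's / Tuesday's / Wednesday's / Monday's / none)
- amount of target at the outlet or at the end, in percent of the starting material put in, Friday's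
- amount of target at the outlet or at the end, in percent of the starting material put in, Tuesday's
- amount of target at the outlet or at the end, in percent of the starting material put in, Wednesday's
- amount of target at the outlet or at the end, in percent of the starting material put in, Monday's

I asked first what the end state must be. In the batch flasks both reversible steps head for balance, and the quench runs one way. Tuesday's and Wednesday's flasks stand for 4.00 min after dosing. With second substrate as charged, the protic impurity has a mean life of about 0.0784 min, much shorter than that hold. So I took 0.0300 M of second substrate as lost in each batch flask, whatever the order of charging.

Next I asked how fast balance comes. Target returns to starting material and reagent with a mean life of 0.659 min, and I used this return time as my clock for the approach. For 20 min that gives 30.3. I called this the return number, the time allowed divided by the return time. Tuesday's and Wednesday's holds give 6.07, which by that clock leaves about 0.231% of the distance to balance. I therefore expected these flasks to match Friday's, under thermodynamic control.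

Last I asked what Monday's tank loses, since it stands short of balance. Its steady state divides the equilibrium constant of the first step by one plus the inverse return number. At equal reagent, target's share falls by the share made times the share unmade, over one plus the return number. That product is at most a quarter, so I reckoned that at equal reagent Monday's tank trails by at most about 0.8 percentage points, less than the margin. I committed to no winner.

The forecast gave 45.7% for Friday's, 45.7% for Tuesday's, 45.7% for Wednesday's and 45.1% for Monday's, with best none, holding of the batch flasks that “all three end at the same equilibrium”.

The simulation gave 45.7% for Friday's, 45.7% for Tuesday's, 45.7% for Wednesday's and 45.1% for Monday's, so best was none. Monday's tank set a mean residence time of 20 min against a return time of 0.659 min, a return number of 30.3, and it stood 0.60 points below Friday's flask, inside my ceiling of 0.8 points, with starting material at 0.165 M throughout the tank. Friday's flask, left to 200 min, had a return number of 303 and read 45.7%.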